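**Plan**

- Locants: ring A carbons C1'–C6' (C1' bears the carbonyl), side chain C1''–C4'' on C3'. The retrosynthesis first cuts the aryl ketone bond C1'–C(=O), giving a ring A aryllithium and the cinnamoyl Weinreb amide 14. It then cuts C3'–C1'' and C2''–C3'' in a single operation, with C2''–OH traced back to C2''–B.
- Enabling feature: the two-carbon unit C1''–C2'' lies between ring A carbon C3' and the isopropenyl carbon C3'', and C2'' is the only stereocentre and carries the heteroatom. A vinylboronate gives exactly this pattern when an aryl group adds to its terminus while an alkenyl group shifts onto the boron-bearing carbon.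
- Forward: the symmetric ring A bromide 4, vinylboronate 6 and isopropenyllithium 7 are joined to give boronate 9. Oxidation, silylation, ortho-lithiation at one of the two equivalent free ring A positions, acylation with 14 and global deprotection follow. No ring is formed; both benzene rings are bought.
- Stereochemistry: the (R) centre is set as a C–B centre by the chiral palladium catalyst and passes to C–O with retention. The E alkene is inherited from 4-hydroxycinnamic acid.

Key step: step 3

Assumption: L* is the enantiomer of the Mandyphos ligand 1,1'-bis[bis(3,5-dimethylphenyl)phosphino]-2,2'-bis[α-(dimethylamino)benzyl]ferrocene that delivers the (R)-configured C–B centre. Both antipodes are commercial, and the sense of induction is to be confirmed on the first batch by Mosher ester analysis of alcohol 10.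

**Route**

Step 1
Reactants: 1 5-methoxyresorcinol
Product: 2 1-methoxy-3,5-bis(methoxymethoxy)benzene
Conditions: NaH, MOMCl, DMF, 0 °C to rt
Reagents that add atoms: chloromethyl methyl ether (MOMCl), COCCl
Why: Williamson-type O-alkylation of the two sodium phenoxides with the reactive α-chloro ether should install both acetal ethers, which later serve as directing groups for lithiation.

Step 2
Reactants: 2 1-methoxy-3,5-bis(methoxymethoxy)benzene
Product: 4 2-bromo-5-methoxy-1,3-bis(methoxymethoxy)benzene, via aryllithium 3 (not isolated)
Conditions: n-BuLi, THF, 0 °C; then BrCCl2CCl2Br, −78 °C to rt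
Reagents that add atoms: 1,2-dibromotetrachloroethane, BrC(Cl)(Cl)C(Cl)(Cl)Br
Why: Directed ortho-metalation should occur at the carbon flanked by both chelating methoxymethoxy groups, the strongest directing combination on the ring, and the aryllithium takes up electrophilic bromine from the dibromide with loss of tetrachloroethylene.

Step 3
Reactants: 4 2-bromo-5-methoxy-1,3-bis(methoxymethoxy)benzene; 5 2-bromopropene; 6 vinylboronic acid pinacol ester
Product: 9 2-[(2R)-1-[4-methoxy-2,6-bis(methoxymethoxy)phenyl]-3-methylbut-3-en-2-yl]-4,4,5,5-tetramethyl-1,3,2-dioxaborolane, via isopropenyllithium 7 (not isolated), via lithium borate complex 8 (not isolated)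
Conditions: 5, t-BuLi (2 equiv), Et2O, −78 °C; then 6, −78 °C to rt; solvent switch to THF; 4, Pd(OAc)2 (3 mol %), L* (3.6 mol %), NaOTf, THF, 60 °C
Reagents that add atoms: none
Why: Lithium–bromine exchange on 5 gives 7, which adds to boron of 6 to form the four-coordinate bis(alkenyl)borate 8; zerovalent palladium formed from Pd(OAc)2 and L* inserts into the C–Br bond of 4, and NaOTf removes bromide so that the cationic aryl divalent palladium can bind the unsubstituted vinyl group of 8. Coordination makes the boron-bearing vinyl carbon electrophilic, the isopropenyl group shifts from boron to that carbon anti to palladium (1,2-metallate rearrangement), and reductive elimination from the resulting alkyl(aryl)palladium joins the former vinyl terminus to the ring carbon between the two acetal ethers, returning zerovalent palladium. The closest known reaction type is the palladium-catalysed enantioselective conjunctive cross-coupling of bis(alkenyl)borates with aryl electrophiles, which gives α-chiral allylic boronic esters and admits aryl bromides when a triflate salt scavenges halide. No ring is closed. The new C–B stereocentre (R) is controlled by the C2-symmetric ligand L*, which fixes the face of the palladium-bound vinyl group that receives the migrating carbon. The step needs vinyl rather than isopropenyl as the acceptor and needs the metallate shift to outrun direct boron-to-palladium transfer of an alkenyl group; the weaker binding of the 1,1-disubstituted alkene to the crowded metal should secure the first, and the chelating wide-bite-angle ligand on a cationic, halide-free palladium centre the second.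

Step 4
Reactants: 9 2-[(2R)-1-[4-methoxy-2,6-bis(methoxymethoxy)phenyl]-3-methylbut-3-en-2-yl]-4,4,5,5-tetramethyl-1,3,2-dioxaborolane
Product: 10 (2R)-1-[4-methoxy-2,6-bis(methoxymethoxy)phenyl]-3-methylbut-3-en-2-ol
Conditions: 30% H2O2, 3 M NaOH, THF, 0 °C to rt
Reagents that add atoms: hydrogen peroxide, OO
Why: Organoborane oxidation proceeds by hydroperoxide addition to boron and 1,2-shift of carbon from boron to oxygen with retention, so the (R) C–B centre should become the (R) carbinol without allylic transposition, while the acetal ethers and the unactivated alkene are inert to alkaline peroxide.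

Step 5
Reactants: 10 (2R)-1-[4-methoxy-2,6-bis(methoxymethoxy)phenyl]-3-methylbut-3-en-2-ol
Product: 11 tert-butyl{[(2R)-1-[4-methoxy-2,6-bis(methoxymethoxy)phenyl]-3-methylbut-3-en-2-yl]oxy}dimethylsilane
Conditions: TBSCl, imidazole, DMF, rt
Reagents that add atoms: tert-butyldimethylsilyl chloride (TBSCl), CC(C)(C)[Si](C)(C)Cl
Why: Imidazole-promoted silylation of the secondary alcohol masks the only acidic proton before the organolithium step and leaves the C–O stereocentre untouched.

Step 6
Reactants: 12 4-hydroxycinnamic acid
Product: 13 (E)-3-(4-hydroxyphenyl)-N-methoxy-N-methylprop-2-enamide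
Conditions: MeNHOMe·HCl, EDC·HCl (1-ethyl-3-(3-dimethylaminopropyl)carbodiimide hydrochloride), HOBt (1-hydroxybenzotriazole), i-Pr2NEt, DMF, 0 °C to rt
Reagents that add atoms: N,O-dimethylhydroxylamine hydrochloride, CNOC.Cl
Why: Carbodiimide-mediated amide coupling through the benzotriazolyl active ester should be chemoselective, because the amine is far more nucleophilic than the phenol, and the E alkene is not affected.

Step 7
Reactants: 13 (E)-3-(4-hydroxyphenyl)-N-methoxy-N-methylprop-2-enamide
Product: 14 (E)-N-methoxy-3-[4-(methoxymethoxy)phenyl]-N-methylprop-2-enamide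
Conditions: MOMCl, i-Pr2NEt, CH2Cl2, 0 °C to rt
Reagents that add atoms: chloromethyl methyl ether (MOMCl), COCCl
Why: O-alkylation of the phenol with the α-chloro ether under amine base gives the same acetal protecting group as on ring A, so a single final operation can remove all of them.

Step 8
Reactants: 11 tert-butyl{[(2R)-1-[4-methoxy-2,6-bis(methoxymethoxy)phenyl]-3-methylbut-3-en-2-yl]oxy}dimethylsilane; 14 (E)-N-methoxy-3-[4-(methoxymethoxy)phenyl]-N-methylprop-2-enamide
Product: 17 (E)-1-[3-[(2R)-2-(tert-butyldimethylsilyloxy)-3-methylbut-3-en-1-yl]-6-methoxy-2,4-bis(methoxymethoxy)phenyl]-3-[4-(methoxymethoxy)phenyl]prop-2-en-1-one, via ring A aryllithium 15 (not isolated), via lithium hemiaminal adduct 16 (not isolated)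
Conditions: n-BuLi, TMEDA, THF, −20 to 0 °C; then 14, −78 to 0 °C; aq NH4Cl
Reagents that add atoms: none
Why: Directed ortho-metalation should take place at the ring carbon between the methoxymethoxy and methoxy groups (the two free positions are equivalent, so no regiocontrol is needed), and 1,2-addition of the aryllithium to the Weinreb amide gives a chelated tetrahedral adduct that releases the enone only on work-up (Weinreb ketone synthesis), which prevents over-addition.

Step 9
Reactants: 17 (E)-1-[3-[(2R)-2-(tert-butyldimethylsilyloxy)-3-methylbut-3-en-1-yl]-6-methoxy-2,4-bis(methoxymethoxy)phenyl]-3-[4-(methoxymethoxy)phenyl]prop-2-en-1-one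
Product: 18 (E)-1-[2,4-dihydroxy-3-[(2R)-2-hydroxy-3-methylbut-3-en-1-yl]-6-methoxyphenyl]-3-(4-hydroxyphenyl)prop-2-en-1-one
Conditions: 3 M aq HCl, MeOH, rt
Reagents that add atoms: none
Why: Acid-catalysed methanolysis should cleave the three aryl methoxymethyl acetals and the secondary silyl ether in one operation under conditions mild enough that the carbinol C–O bond is not ionised, so the (R) centre is kept.

**Compound list**

1 | 5-methoxyresorcinol | COc1cc(O)cc(O)c1 | starting material
2 | 1-methoxy-3,5-bis(methoxymethoxy)benzene | COCOc1cc(OC)cc(OCOC)c1 | intermediate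
3 | [4-methoxy-2,6-bis(methoxymethoxy)phenyl]lithium | [Li]c1c(OCOC)cc(OC)cc1OCOC | intermediate
4 | 2-bromo-5-methoxy-1,3-bis(methoxymethoxy)benzene | COCOc1cc(OC)cc(OCOC)c1Br | intermediate
5 | 2-bromopropene | C=C(C)Br | starting material
6 | vinylboronic acid pinacol ester | C=CB1OC(C)(C)C(C)(C)O1 | starting material
7 | isopropenyllithium | [Li]C(C)=C | intermediate
8 | lithium isopropenyl(vinyl)(pinacolato)borate | [Li+].C=C[B-]1(C(C)=C)OC(C)(C)C(C)(C)O1 | intermediate
9 | 2-[(2R)-1-[4-methoxy-2,6-bis(methoxymethoxy)phenyl]-3-methylbut-3-en-2-yl]-4,4,5,5-tetramethyl-1,3,2-dioxaborolane | C=C(C)[C@H](B1OC(C)(C)C(C)(C)O1)Cc1c(OCOC)cc(OC)cc1OCOC | intermediate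
10 | (2R)-1-[4-methoxy-2,6-bis(methoxymethoxy)phenyl]-3-methylbut-3-en-2-ol | C=C(C)[C@H](O)Cc1c(OCOC)cc(OC)cc1OCOC | intermediate
11 | tert-butyl{[(2R)-1-[4-methoxy-2,6-bis(methoxymethoxy)phenyl]-3-methylbut-3-en-2-yl]oxy}dimethylsilane | C=C(C)[C@H](O[Si](C)(C)C(C)(C)C)Cc1c(OCOC)cc(OC)cc1OCOC | intermediate
12 | 4-hydroxycinnamic acid | O=C(O)/C=C/c1ccc(O)cc1 | starting material
13 | (E)-3-(4-hydroxyphenyl)-N-methoxy-N-methylprop-2-enamide | CON(C)C(=O)/C=C/c1ccc(O)cc1 | intermediate
14 | (E)-N-methoxy-3-[4-(methoxymethoxy)phenyl]-N-methylprop-2-enamide | CON(C)C(=O)/C=C/c1ccc(OCOC)cc1 | intermediate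
15 | ring A aryllithium of 11, lithium between the methoxy and a methoxymethoxy group | C=C(C)[C@H](O[Si](C)(C)C(C)(C)C)Cc1c(OCOC)cc(OC)c([Li])c1OCOC | intermediate
16 | lithium N-methoxy-N-methyl hemiaminal adduct of 15 and 14 | C=C(C)[C@H](O[Si](C)(C)C(C)(C)C)Cc1c(OCOC)cc(OC)c(C(O[Li])(N(C)OC)/C=C/c2ccc(OCOC)cc2)c1OCOC | intermediate
17 | (E)-1-[3-[(2R)-2-(tert-butyldimethylsilyloxy)-3-methylbut-3-en-1-yl]-6-methoxy-2,4-bis(methoxymethoxy)phenyl]-3-[4-(methoxymethoxy)phenyl]prop-2-en-1-one | C=C(C)[C@H](O[Si](C)(C)C(C)(C)C)Cc1c(OCOC)cc(OC)c(C(=O)/C=C/c2ccc(OCOC)cc2)c1OCOC | intermediate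
18 | (E)-1-[2,4-dihydroxy-3-[(2R)-2-hydroxy-3-methylbut-3-en-1-yl]-6-methoxyphenyl]-3-(4-hydroxyphenyl)prop-2-en-1-one | C=C(C)[C@H](O)Cc1c(O)cc(OC)c(C(=O)/C=C/c2ccc(O)cc2)c1O | target

**Step count and risks**

Total steps: 9. Longest linear sequence: 7 (steps 1, 2, 3, 4, 5, 8, 9); steps 6 and 7 form the two-step side branch to 14.

Steps most likely to fail:

1. Step 3. Oxidative addition into the electron-rich, doubly ortho-alkoxylated C–Br bond may be slow, so that direct alkenyl transfer from boron to palladium or decomposition of the borate outruns the metallate shift, and the crowded aryl group may erode facial discrimination. The fallback sets out from 2 and comes back at 10. Aryllithium 3, generated from 2 as in step 2, would be alkylated with prenyl bromide (catalytic CuBr·SMe2) to give 5-methoxy-1,3-bis(methoxymethoxy)-2-(3-methylbut-2-en-1-yl)benzene F1. Shi asymmetric epoxidation of its trisubstituted alkene with the D-fructose-derived ketone 1,2:4,5-di-O-isopropylidene-β-D-erythro-2,3-hexodiulo-2,6-pyranose and Oxone (2KHSO5·KHSO4·K2SO4) at pH 10.5 should give (3R)-3-[4-methoxy-2,6-bis(methoxymethoxy)benzyl]-2,2-dimethyloxirane F2. Base-induced isomerisation of the epoxide with Et2Al(TMP) (diethylaluminium 2,2,6,6-tetramethylpiperidide) in toluene at 0 °C removes a methyl proton and opens the tertiary C–O bond; the secondary C–O bond and its configuration stay intact, which leads to alcohol 10.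

2. Step 8. Competing deprotonation at the benzylic methylene or at the allylic silyloxy carbon, or conjugate addition of the aryllithium to the cinnamoyl amide, may divert the acylation. The fallback sets out from 11 and comes back at 17. Electrophilic bromination of the very electron-rich ring with N-bromosuccinimide in MeCN at −20 °C should give the ring A bromide F3. Bromine–lithium exchange with t-BuLi at −78 °C regenerates 15 without any acid–base competition. Trapping with N-methoxy-N-methylacetamide passes through the lithium hemiaminal adduct F4 and gives the methyl ketone F5 on work-up. Claisen–Schmidt condensation of F5 with commercial 4-(methoxymethoxy)benzaldehyde (KOH, EtOH, rt) then forms the E enone 17.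

3. Step 9. Protic acid may trigger cyclisation of a liberated ortho-phenol onto the isopropenyl carbinol chain, or closure of the 2'-hydroxychalcone to a flavanone, before all acetals are cleaved. The fallback sets out from 17 and comes back at 18. The three aryl methoxymethyl ethers would be exchanged for silyl ethers under non-acidic conditions with TESOTf and 2,2'-bipyridyl in CH2Cl2 at 0 °C, which gives the tris(triethylsilyl) tert-butyldimethylsilyl ether F6. All four silyl groups are then removed with fluoride (HF·pyridine, THF, 0 °C) to give 18.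

**Further compounds**

F1 | step 3 | 5-methoxy-1,3-bis(methoxymethoxy)-2-(3-methylbut-2-en-1-yl)benzene | CC(C)=CCc1c(OCOC)cc(OC)cc1OCOC
F2 | step 3 | (3R)-3-[4-methoxy-2,6-bis(methoxymethoxy)benzyl]-2,2-dimethyloxirane | CC1(C)[C@H](O1)Cc2c(OCOC)cc(OC)cc2OCOC
F3 | step 8 | {[(2R)-1-[3-bromo-4-methoxy-2,6-bis(methoxymethoxy)phenyl]-3-methylbut-3-en-2-yl]oxy}(tert-butyl)dimethylsilane | C=C(C)[C@H](O[Si](C)(C)C(C)(C)C)Cc1c(OCOC)cc(OC)c(Br)c1OCOC
F4 | step 8 | lithium N-methoxy-N-methyl hemiaminal adduct of 15 and N-methoxy-N-methylacetamide | C=C(C)[C@H](O[Si](C)(C)C(C)(C)C)Cc1c(OCOC)cc(OC)c(C(C)(O[Li])N(C)OC)c1OCOC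
F5 | step 8 | 1-[3-[(2R)-2-(tert-butyldimethylsilyloxy)-3-methylbut-3-en-1-yl]-6-methoxy-2,4-bis(methoxymethoxy)phenyl]ethan-1-one | C=C(C)[C@H](O[Si](C)(C)C(C)(C)C)Cc1c(OCOC)cc(OC)c(C(C)=O)c1OCOC
F6 | step 9 | (E)-1-[3-[(2R)-2-(tert-butyldimethylsilyloxy)-3-methylbut-3-en-1-yl]-6-methoxy-2,4-bis(triethylsilyloxy)phenyl]-3-[4-(triethylsilyloxy)phenyl]prop-2-en-1-one | C=C(C)[C@H](O[Si](C)(C)C(C)(C)C)Cc1c(O[Si](CC)(CC)CC)cc(OC)c(C(=O)/C=C/c2ccc(O[Si](CC)(CC)CC)cc2)c1O[Si](CC)(CC)CC
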